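The 1-formylvinyl group on C2 is read as a methylenated α-keto acetal. This uncovers a β-hydroxy ketone running from the C3 oxygen through C2 to the side-chain carbon, with O1 making C2 the α-carbon of an aryloxy ketone. The dihydrofuran ring (O1, C2, C3, C3a, C7a) is therefore closed at the C2–C3 bond by a proline-catalysed intramolecular aldol addition of that α-carbon to the ortho aldehyde of an achiral keto aldehyde, which forms the ring and sets C2 and C3 cis with absolute control in one operation. Methylenation, conversion of the aryl bromide into the (R)-angeloyloxyethyl arm and acetal hydrolysis finish the synthesis.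

Key step: step 2

Remark: atom labels follow 2,3-dihydro-1-benzofuran numbering; the sense of induction in step 2 is assigned from the Houk–List model, and 1, 2 and 13 are taken as purchasable.

Step 1
Reactants: 1 5-bromo-2-hydroxybenzaldehyde; 2 3-bromo-1,1-dimethoxypropan-2-one
Product: 3 5-bromo-2-(3,3-dimethoxy-2-oxopropoxy)benzaldehyde
Conditions: K2CO3, acetone, 0 °C to rt
Reagents that add atoms: 3-bromo-1,1-dimethoxypropan-2-one (2), COC(OC)C(=O)CBr
Why: Williamson etherification, in which the acidic phenol of 1 is deprotonated by K2CO3 and displaces the very reactive α-bromo ketone, under conditions mild enough that the base should not yet trigger a racemic aldol closure of 3; no stereocentre is formed.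

Step 2
Reactants: 3 5-bromo-2-(3,3-dimethoxy-2-oxopropoxy)benzaldehyde
Product: 6 1-[(2S,3R)-5-bromo-3-hydroxy-2,3-dihydro-1-benzofuran-2-yl]-2,2-dimethoxyethan-1-one, via proline enamine 4 (not isolated), via iminium carboxylate 5 (not isolated)
Conditions: (S)-proline (30 mol %), DMSO, rt
Reagents that add atoms: none
Why: (S)-Proline condenses with the α-aryloxy ketone of 3 to give the (E)-enamine 4 on the OCH2 side, whose carbon adds to the ortho aldehyde in a Houk–List transition state in which the proline CO2H hydrogen-bonds the aldehyde oxygen, and hydrolysis of iminium carboxylate 5 releases 6 and the catalyst. The closest known reaction type is the proline-catalysed intramolecular enolexo aldolisation, here with a hydroxyacetone-type α-oxygenated donor. The dihydrofuran ring closes by C2–C3 bond formation in a 5-exo-trig (enolexo) mode. C3 is controlled by the hydrogen bond, which holds the aldehyde oxygen on the side of the enamine carbon and so places the C3–OH cis to the C2 acyl group; C2 and the absolute sense (2S,3R) are controlled by attack on the enamine face syn to the carboxylic acid of (S)-proline. The step needs enamine formation at C2 only and survival of the β-hydroxy ketone without dehydration to the aromatic benzofuran: the other α-carbon is a hindered acetal methine, both α-carbons of 6 are tertiary so the product is not re-activated by the catalyst, and the non-basic medium at room temperature disfavours E1cB loss of water.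

Step 3
Reactants: 6 1-[(2S,3R)-5-bromo-3-hydroxy-2,3-dihydro-1-benzofuran-2-yl]-2,2-dimethoxyethan-1-one
Product: 7 (2R,3R)-5-bromo-2-(3,3-dimethoxyprop-1-en-2-yl)-2,3-dihydro-1-benzofuran-3-ol
Conditions: Zn, CH2Br2, TiCl4, THF/CH2Cl2, 0 °C to rt; aq. NaHCO3
Reagents that add atoms: dibromomethane, BrCBr
Why: Takai–Lombardo methylenation, in which the non-basic zinc–titanium methylene reagent converts the activated α-oxygenated ketone into the 1,1-disubstituted alkene without enolising C2, so the cis arrangement is kept (the C2 descriptor changes to R only through the change in substituent priority) while the free hydroxyl, the acetal and the aryl bromide are tolerated.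

Step 4
Reactants: 7 (2R,3R)-5-bromo-2-(3,3-dimethoxyprop-1-en-2-yl)-2,3-dihydro-1-benzofuran-3-ol
Product: 10 1-[(2R,3R)-2-(3,3-dimethoxyprop-1-en-2-yl)-3-hydroxy-2,3-dihydro-1-benzofuran-5-yl]ethan-1-one, via dilithio species 8 (not isolated), via lithium hemiaminal 9 (not isolated)
Conditions: n-BuLi (2.2 equiv), THF, −78 °C; MeC(O)N(OMe)Me, −78 to 0 °C; aq. NH4Cl
Reagents that add atoms: N-methoxy-N-methylacetamide, CC(=O)N(C)OC
Why: Bromine–lithium exchange followed by Weinreb ketone synthesis, in which the first equivalent of n-BuLi forms the C3 alkoxide, the second exchanges the aryl bromide at −78 °C faster than any C–H deprotonation, and acylation stops at the chelated adduct 9 that gives the methyl ketone on work-up; no stereocentre is touched.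

Step 5
Reactants: 10 1-[(2R,3R)-2-(3,3-dimethoxyprop-1-en-2-yl)-3-hydroxy-2,3-dihydro-1-benzofuran-5-yl]ethan-1-one
Product: 11 (2R,3R)-5-acetyl-2-(3,3-dimethoxyprop-1-en-2-yl)-2,3-dihydro-1-benzofuran-3-yl acetate
Conditions: Ac2O, pyridine, 4-(dimethylamino)pyridine (cat.), CH2Cl2, 0 °C
Reagents that add atoms: acetic anhydride, CC(=O)OC(C)=O
Why: Nucleophile-catalysed acetylation of the secondary benzylic alcohol with retention at C3, the weak base and low temperature being chosen to avoid anti-elimination of the new acetate towards the benzofuran.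

Step 6
Reactants: 11 (2R,3R)-5-acetyl-2-(3,3-dimethoxyprop-1-en-2-yl)-2,3-dihydro-1-benzofuran-3-yl acetate
Product: 12 (2R,3R)-2-(3,3-dimethoxyprop-1-en-2-yl)-5-[(1R)-1-hydroxyethyl]-2,3-dihydro-1-benzofuran-3-yl acetate
Conditions: RuCl(p-cymene)[(R,R)-TsNCH(Ph)CH(Ph)NH2] (1 mol %), HCO2Na, H2O/THF, 40 °C
Reagents that add atoms: none
Why: Noyori–Ikariya asymmetric transfer hydrogenation, in which hydride and proton are delivered to the aryl methyl ketone in an outer-sphere six-membered transition state organised by a CH–π contact between p-cymene and the arene, so that the (R,R)-diamine ligand should set the new carbinol centre as R under catalyst control while the near-neutral formate medium leaves acetate, acetal and the isolated alkene untouched.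

Step 7
Reactants: 12 (2R,3R)-2-(3,3-dimethoxyprop-1-en-2-yl)-5-[(1R)-1-hydroxyethyl]-2,3-dihydro-1-benzofuran-3-yl acetate; 13 angelic acid, (2Z)-2-methylbut-2-enoic acid
Product: 15 (1R)-1-[(2R,3R)-3-acetoxy-2-(3,3-dimethoxyprop-1-en-2-yl)-2,3-dihydro-1-benzofuran-5-yl]ethyl (2Z)-2-methylbut-2-enoate, via mixed anhydride 14 (not isolated)
Conditions: 2,4,6-trichlorobenzoyl chloride, Et3N, toluene, rt; then 12, 4-(dimethylamino)pyridine (cat.), toluene, rt to 40 °C
Reagents that add atoms: angelic acid (13), C/C=C(/C)C(=O)O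
Why: Yamaguchi esterification, in which the pre-formed mixed anhydride 14 acylates the secondary alcohol at the less hindered angeloyl carbonyl with retention at the carbinol centre, and the low loading of nucleophilic catalyst should limit Z-to-E isomerisation to the tiglate.

Step 8
Reactants: 15 (1R)-1-[(2R,3R)-3-acetoxy-2-(3,3-dimethoxyprop-1-en-2-yl)-2,3-dihydro-1-benzofuran-5-yl]ethyl (2Z)-2-methylbut-2-enoate
Product: 16 (1R)-1-[(2R,3R)-3-acetoxy-2-(3-oxoprop-1-en-2-yl)-2,3-dihydro-1-benzofuran-5-yl]ethyl (2Z)-2-methylbut-2-enoate (CNP0294391.3)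
Conditions: oxalic acid (aq.) on SiO2, CH2Cl2, rt
Reagents that add atoms: water, O
Why: Acid-catalysed acetal hydrolysis through an alkene-conjugated oxocarbenium ion should unmask the enal under conditions too weakly acidic to ionise the benzylic acetate or the p-alkoxybenzylic angelate; no stereocentre is affected.

Compound list
1 | 5-bromo-2-hydroxybenzaldehyde | O=Cc1cc(Br)ccc1O | starting material
2 | 3-bromo-1,1-dimethoxypropan-2-one | COC(OC)C(=O)CBr | starting material
3 | 5-bromo-2-(3,3-dimethoxy-2-oxopropoxy)benzaldehyde | COC(OC)C(=O)COc1ccc(Br)cc1C=O | intermediate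
4 | (E)-enamine of 3 and (S)-proline, formed in the flask | COC(OC)/C(N1CCC[C@H]1C(=O)O)=C\Oc1ccc(Br)cc1C=O | intermediate
5 | iminium carboxylate of the aldol adduct, formed in the flask | COC(OC)C(=[N+]1CCC[C@H]1C(=O)[O-])[C@H]1Oc2ccc(Br)cc2[C@H]1O | intermediate
6 | 1-[(2S,3R)-5-bromo-3-hydroxy-2,3-dihydro-1-benzofuran-2-yl]-2,2-dimethoxyethan-1-one (cis) | COC(OC)C(=O)[C@H]1Oc2ccc(Br)cc2[C@H]1O | intermediate
7 | (2R,3R)-5-bromo-2-(3,3-dimethoxyprop-1-en-2-yl)-2,3-dihydro-1-benzofuran-3-ol | C=C(C(OC)OC)[C@H]1Oc2ccc(Br)cc2[C@H]1O | intermediate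
8 | C5-lithio lithium C3-alkoxide of 7, formed in the flask | C=C(C(OC)OC)[C@H]1Oc2ccc([Li])cc2[C@H]1O[Li] | intermediate
9 | lithium N-methoxy-N-methyl hemiaminal adduct (C3 lithium alkoxide), formed in the flask | C=C(C(OC)OC)[C@H]1Oc2ccc(C(C)(O[Li])N(C)OC)cc2[C@H]1O[Li] | intermediate
10 | 1-[(2R,3R)-2-(3,3-dimethoxyprop-1-en-2-yl)-3-hydroxy-2,3-dihydro-1-benzofuran-5-yl]ethan-1-one | C=C(C(OC)OC)[C@H]1Oc2ccc(C(C)=O)cc2[C@H]1O | intermediate
11 | (2R,3R)-5-acetyl-2-(3,3-dimethoxyprop-1-en-2-yl)-2,3-dihydro-1-benzofuran-3-yl acetate | C=C(C(OC)OC)[C@H]1Oc2ccc(C(C)=O)cc2[C@H]1OC(C)=O | intermediate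
12 | (2R,3R)-2-(3,3-dimethoxyprop-1-en-2-yl)-5-[(1R)-1-hydroxyethyl]-2,3-dihydro-1-benzofuran-3-yl acetate | C=C(C(OC)OC)[C@H]1Oc2ccc([C@@H](C)O)cc2[C@H]1OC(C)=O | intermediate
13 | angelic acid, (2Z)-2-methylbut-2-enoic acid | C/C=C(/C)C(=O)O | starting material
14 | (2Z)-2-methylbut-2-enoic 2,4,6-trichlorobenzoic anhydride, formed in the flask | C/C=C(/C)C(=O)OC(=O)c1c(Cl)cc(Cl)cc1Cl | intermediate
15 | (1R)-1-[(2R,3R)-3-acetoxy-2-(3,3-dimethoxyprop-1-en-2-yl)-2,3-dihydro-1-benzofuran-5-yl]ethyl (2Z)-2-methylbut-2-enoate | C=C(C(OC)OC)[C@H]1Oc2ccc([C@@H](C)OC(=O)/C(C)=C\C)cc2[C@H]1OC(C)=O | intermediate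
16 | (1R)-1-[(2R,3R)-3-acetoxy-2-(3-oxoprop-1-en-2-yl)-2,3-dihydro-1-benzofuran-5-yl]ethyl (2Z)-2-methylbut-2-enoate | C=C(C=O)[C@H]1Oc2ccc([C@@H](C)OC(=O)/C(C)=C\C)cc2[C@H]1OC(C)=O | target

Total step count: 8. Longest linear sequence: 8 steps (1 to 16).

Steps most likely to fail

Step 2. The aldol may lose water to the aromatic 2-acylbenzofuran, or the hydrogen-bonded transition state may discriminate the enantiotopic faces too weakly. The fallback sets out from 3 and comes back at 7. The ring is closed without asymmetric induction by soft enolisation (MgBr2·OEt2, i-Pr2NEt, CH2Cl2, −20 °C). The magnesium chelate between enolate and aldehyde oxygens should again give the cis aldol at a temperature where dehydration is slow, now as the racemate, that is 6 together with its enantiomer 1-[(2R,3S)-5-bromo-3-hydroxy-2,3-dihydro-1-benzofuran-2-yl]-2,2-dimethoxyethan-1-one F1. Methylenation as in step 3 then gives 7 together with (2S,3S)-5-bromo-2-(3,3-dimethoxyprop-1-en-2-yl)-2,3-dihydro-1-benzofuran-3-ol F2. Lipase-catalysed kinetic resolution (Candida antarctica lipase B, vinyl acetate, MTBE, 30 °C) is expected, by analogy with 1-indanol-type carbinols, to acylate the (3S)-alcohol to (2S,3S)-5-bromo-2-(3,3-dimethoxyprop-1-en-2-yl)-2,3-dihydro-1-benzofuran-3-yl acetate F3. Unreacted 7 is separated and enters step 4.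

Step 3. The Lewis-acidic reagent may ionise the ortho-oxygenated benzylic C3–OH and drive aromatisation, or methylenation of the doubly branched ketone may stall. The fallback sets out from 6 and comes back at 7. Compound 6 is silylated (Et3SiOTf, 2,6-lutidine, CH2Cl2, −78 °C) to 1-[(2S,3R)-5-bromo-3-(triethylsilyloxy)-2,3-dihydro-1-benzofuran-2-yl]-2,2-dimethoxyethan-1-one F4. This is methylenated under neutral conditions with Cp2TiMe2 (toluene, 65 °C) to [(2R,3R)-5-bromo-2-(3,3-dimethoxyprop-1-en-2-yl)-2,3-dihydro-1-benzofuran-3-yl]oxy(triethyl)silane F5, and desilylation (Bu4NF, AcOH, THF, 0 °C) gives 7.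

Step 7. Nucleophile-induced Z-to-E isomerisation of the activated angeloyl unit may deliver tiglate, or acylation of the benzylic alcohol may be slow. The fallback sets out from 12 and comes back at 15. Compound 12 is esterified with 2-[bis(2,2,2-trifluoroethoxy)phosphoryl]propanoic acid (N,N'-dicyclohexylcarbodiimide, 4-(dimethylamino)pyridine, CH2Cl2, 0 °C) to (1R)-1-[(2R,3R)-3-acetoxy-2-(3,3-dimethoxyprop-1-en-2-yl)-2,3-dihydro-1-benzofuran-5-yl]ethyl 2-[bis(2,2,2-trifluoroethoxy)phosphoryl]propanoate F6. Still–Gennari olefination (KN(SiMe3)2, 18-crown-6, THF, −78 °C; then acetaldehyde) builds the (Z)-2-methylbut-2-enoate on the molecule and should give 15.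

Further compounds
F1 | step 2 | 1-[(2R,3S)-5-bromo-3-hydroxy-2,3-dihydro-1-benzofuran-2-yl]-2,2-dimethoxyethan-1-one | COC(OC)C(=O)[C@@H]1Oc2ccc(Br)cc2[C@@H]1O
F2 | step 2 | (2S,3S)-5-bromo-2-(3,3-dimethoxyprop-1-en-2-yl)-2,3-dihydro-1-benzofuran-3-ol | C=C(C(OC)OC)[C@@H]1Oc2ccc(Br)cc2[C@@H]1O
F3 | step 2 | (2S,3S)-5-bromo-2-(3,3-dimethoxyprop-1-en-2-yl)-2,3-dihydro-1-benzofuran-3-yl acetate | C=C(C(OC)OC)[C@@H]1Oc2ccc(Br)cc2[C@@H]1OC(C)=O
F4 | step 3 | 1-[(2S,3R)-5-bromo-3-(triethylsilyloxy)-2,3-dihydro-1-benzofuran-2-yl]-2,2-dimethoxyethan-1-one | COC(OC)C(=O)[C@H]1Oc2ccc(Br)cc2[C@H]1O[Si](CC)(CC)CC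
F5 | step 3 | [(2R,3R)-5-bromo-2-(3,3-dimethoxyprop-1-en-2-yl)-2,3-dihydro-1-benzofuran-3-yl]oxy(triethyl)silane | C=C(C(OC)OC)[C@H]1Oc2ccc(Br)cc2[C@H]1O[Si](CC)(CC)CC
F6 | step 7 | (1R)-1-[(2R,3R)-3-acetoxy-2-(3,3-dimethoxyprop-1-en-2-yl)-2,3-dihydro-1-benzofuran-5-yl]ethyl 2-[bis(2,2,2-trifluoroethoxy)phosphoryl]propanoate | C=C(C(OC)OC)[C@H]1Oc2ccc([C@@H](C)OC(=O)C(C)P(=O)(OCC(F)(F)F)OCC(F)(F)F)cc2[C@H]1OC(C)=O
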